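The plan removes both carbon substituents from C4, that is C4–C5 and C4–CH3 (the chain is numbered from carbinol C1 to isopropyl methine C16). It exploits the homoallylic array O–C1–C2–C3=C4. This array is folded back into a 2,3-dihydrofuran ring whose oxygen sits on C4 and whose position 2 (chain C1) carries the 3-furyl ring and the preset (S) centre. The precursor is the 5-tributylstannyl derivative of that ring. After tin–lithium exchange it is bound to copper together with the C5–C16 alkyl chain. The chain then migrates from the metal onto C4 while the C4–O bond breaks, and methyl iodide methylates the resulting vinylcopper. One flask should give two C–C bonds, the E alkene and the free carbinol.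

Key step: step 13

Remark on the chemistry: C14 travels as the TBS ether of a racemic secondary alcohol instead of a ketal, because acid hydrolysis of a ketal at the end would threaten the ionisable 3-furylcarbinyl acetate and could draw the C11=C12 alkene into conjugation with the ketone; compounds 12–26 of the chain series are therefore racemic, 28–32 are C14 epimer pairs, and the extra centre disappears in step 16.

Step 1
Reactants: 1 3-furaldehyde; 2 methyl acrylate
Product: 3 methyl 4-(furan-3-yl)-4-oxobutanoate
Conditions: 3-benzyl-5-(2-hydroxyethyl)-4-methylthiazolium chloride (10 mol %), Et3N, dioxane, 80 °C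
Reagents that add atoms: methyl acrylate (2), C=CC(=O)OC
Why: Stetter reaction, in which the thiazolylidene turns the aldehyde into an acyl anion equivalent that adds 1,4 to the acrylate; heteroaromatic aldehydes and acrylates are standard partners and the furan ring is not involved.

Step 2
Reactants: 3 methyl 4-(furan-3-yl)-4-oxobutanoate
Product: 5 (5S)-5-(furan-3-yl)oxolan-2-one, via hydroxy ester 4 (not isolated)
Conditions: RuCl[(S,S)-TsDPEN](p-cymene) (1 mol %), HCO2H/Et3N 5:2, 40 °C
Reagents that add atoms: none
Why: Noyori-type asymmetric transfer hydrogenation of a heteroaryl alkyl ketone, in which the CH/π contact between the cymene ligand and the furyl ring selects the carbonyl face so that the (S,S) catalyst should set (S) at C1 as it does for aryl alkyl ketones, after which the γ-hydroxy ester closes to the five-membered lactone in the warm acidic medium.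

Step 3
Reactants: 5 (5S)-5-(furan-3-yl)oxolan-2-one
Product: 6 (5S)-5-(furan-3-yl)oxolan-2-ol (both anomers)
Conditions: DIBAL-H (1.1 equiv), CH2Cl2, −78 °C; aq. Rochelle salt
Reagents that add atoms: none
Why: Partial reduction of a γ-lactone, where the tetrahedral aluminium alkoxide persists at −78 °C and gives the lactol only on work-up; C1 takes no part and the anomeric centre is removed later.

Step 4
Reactants: 6 (5S)-5-(furan-3-yl)oxolan-2-ol
Product: 7 (2S)-2-(furan-3-yl)-5-(phenylsulfonyl)oxolane (both C5 epimers)
Conditions: PhSO2H, CaCl2, CH2Cl2, 0 °C → rt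
Reagents that add atoms: benzenesulfinic acid, O=S(O)c1ccccc1
Why: Anomeric substitution of a lactol through its oxocarbenium ion with S-attack of the sulfinate, the standard entry to 2-sulfonyl cyclic ethers; the acid is too weak to ionise the furyl C1–O bond.

Step 5
Reactants: 7 (2S)-2-(furan-3-yl)-5-(phenylsulfonyl)oxolane
Product: 9 tributyl[(5S)-5-(furan-3-yl)-4,5-dihydrofuran-2-yl]stannane, via stannyl sulfone 8 (not isolated)
Conditions: LDA, THF, −78 °C; Bu3SnCl, −78 → 0 °C; then i-Pr2NEt, CHCl3, 60 °C; Et3N-deactivated alumina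
Reagents that add atoms: tributyltin chloride, CCCC[Sn](Cl)(CCCC)CCCC
Why: Sulfone-based stannylation–elimination of a 2-sulfonyl cyclic ether, in which LDA removes the proton flanked by ring oxygen and sulfonyl (by far the most acidic) without touching the furan, Bu3SnCl quenches the carbanion, and amine-assisted loss of benzenesulfinic acid through the oxocarbenium ion leaves the endocyclic stannyl enol ether with C1 untouched.

Step 6
Reactants: 10 isovaleraldehyde; 11 propargyl bromide
Product: 12 (±)-6-methylhept-1-yn-4-ol
Conditions: activated Zn, THF, 0 °C → rt; aqueous work-up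
Reagents that add atoms: propargyl bromide (11), C#CCBr
Why: Barbier-type propargylation, in which the allenylzinc bromide formed in situ attacks the aldehyde in an SE2' manner and should give the homopropargylic alcohol; the new C14 centre is racemic by design because step 16 oxidises it away.

Step 7
Reactants: 12 (±)-6-methylhept-1-yn-4-ol
Product: 13 (±)-tert-butyldimethyl[(6-methylhept-1-yn-4-yl)oxy]silane
Conditions: TBSCl, imidazole, DMF, rt
Reagents that add atoms: tert-butyldimethylsilyl chloride, CC(C)(C)[Si](C)(C)Cl
Why: Imidazole-promoted silylation of a secondary alcohol, giving an ether that resists organoaluminium, organolithium, Grignard and copper reagents.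

Step 8
Reactants: 13 (±)-tert-butyldimethyl[(6-methylhept-1-yn-4-yl)oxy]silane; 14 ethylene oxide
Product: 17 (±)-(3E)-6-[(tert-butyldimethylsilyl)oxy]-4,8-dimethylnon-3-en-1-ol, via alkenyldimethylalane 15 (not isolated), via lithium alkenylalanate 16 (not isolated)
Conditions: Me3Al, Cp2ZrCl2 (25 mol %), CH2Cl2, 0 °C → rt; strip volatiles, hexane; n-BuLi, −78 → 0 °C; ethylene oxide, THF, −78 → 0 °C
Reagents that add atoms: trimethylaluminium, C[Al](C)C; ethylene oxide (14), C1CO1
Why: Negishi zirconium-catalysed methylalumination adds CH3 (to C12) and Al (to C11) syn across the terminal alkyne and so fixes the E C11=C12 geometry, and the more nucleophilic butyl ate complex opens ethylene oxide with retention of that geometry, a known route to (E)-4-methylalk-3-en-1-ols.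

Step 9
Reactants: 17 (±)-(3E)-6-[(tert-butyldimethylsilyl)oxy]-4,8-dimethylnon-3-en-1-ol
Product: 18 (±)-tert-butyl{[(6E)-9-iodo-2,6-dimethylnon-6-en-4-yl]oxy}dimethylsilane
Conditions: I2, PPh3, imidazole, CH2Cl2, 0 °C
Reagents that add atoms: iodine, II
Why: Appel-type iodination (Garegg–Samuelsson conditions), an SN2 displacement of the primary oxyphosphonium ion by iodide under neutral conditions that leave the alkene and silyl ether alone.

Step 10
Reactants: 18 (±)-tert-butyl{[(6E)-9-iodo-2,6-dimethylnon-6-en-4-yl]oxy}dimethylsilane; 19 2,3-dihydrofuran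
Product: 21 (±)-5-{(3E)-6-[(tert-butyldimethylsilyl)oxy]-4,8-dimethylnon-3-en-1-yl}-2,3-dihydrofuran, via 5-lithio-2,3-dihydrofuran 20 (not isolated)
Conditions: 19, t-BuLi, THF, −78 → 0 °C; then 18, −78 °C → rt; basic alumina
Reagents that add atoms: 2,3-dihydrofuran (19), C1CC=CO1
Why: α-Lithiation of a cyclic enol ether followed by SN2 alkylation, where t-BuLi removes the vinylic proton next to oxygen and the alkenyllithium is known to be alkylated by primary homoallylic iodides; the TBS ether is inert.

Step 11
Reactants: 21 (±)-5-{(3E)-6-[(tert-butyldimethylsilyl)oxy]-4,8-dimethylnon-3-en-1-yl}-2,3-dihydrofuran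
Product: 22 (±)-(3E,7E)-10-[(tert-butyldimethylsilyl)oxy]-4,8,12-trimethyltrideca-3,7-dien-1-ol
Conditions: MeMgBr (3 equiv), NiCl2(PPh3)2 (5 mol %), toluene, 80 °C
Reagents that add atoms: methylmagnesium bromide, C[Mg]Br
Why: Nickel-catalysed Kumada-type coupling of an enol ether C(sp2)–O bond (Wenkert coupling), in which oxidative addition and reductive elimination both go with retention, so CH3 takes the place of the ring oxygen cis to C6 and C7=C8 should come out E, as established for 5-alkyl-2,3-dihydrofurans in isoprenoid chain building.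

Step 12
Reactants: 22 (±)-(3E,7E)-10-[(tert-butyldimethylsilyl)oxy]-4,8,12-trimethyltrideca-3,7-dien-1-ol
Product: 23 (±)-tert-butyl{[(6E,10E)-13-iodo-2,6,10-trimethyltrideca-6,10-dien-4-yl]oxy}dimethylsilane (C5–C16 iodide)
Conditions: I2, PPh3, imidazole, CH2Cl2, 0 °C
Reagents that add atoms: iodine, II
Why: The same Appel-type iodination as in step 9, an SN2 reaction at the primary C5 carbinol that does not touch either trisubstituted alkene.

Step 13
Reactants: 9 tributyl[(5S)-5-(furan-3-yl)-4,5-dihydrofuran-2-yl]stannane; 23 C5–C16 iodide; 24 methyl iodide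
Product: 30 (1S,3E,7E,11E)-14-[(tert-butyldimethylsilyl)oxy]-1-(furan-3-yl)-4,8,12,16-trimethylheptadeca-3,7,11-trien-1-ol (C14 epimers), via alkyllithium 25 (not isolated), via alkylcopper 26 (not isolated), via lithiated dihydrofuran 27 (not isolated), via mixed cuprate 28 (not isolated), via alkenylcopper alkoxide 29 (not isolated)
Conditions: 23, t-BuLi (2 equiv), Et2O/pentane, −78 °C; CuBr·SMe2 (1 equiv), Et2O/Me2S, −78 → −40 °C; 9 (1.2 equiv), n-BuLi, THF, −78 °C, cannulated in at −78 °C; warm to 0 °C → rt; MeI (excess), 0 °C → rt; aq. NH4Cl/NH3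
Reagents that add atoms: methyl iodide (24), CI
Why: Tin–lithium exchange at −78 °C gives alkenyllithium 27, which binds to alkylcopper 26 to form cuprate 28 with both carbon ligands on one copper; on warming, the C5 ligand moves from copper to C4 in the alkene plane at the side opposite the C4–O bond, that bond breaks, and the oxygen ends as the C1 lithium alkoxide of alkenylcopper 29. The closest known reaction type is the copper-mediated 1,2-metallate rearrangement of α-metallated cyclic enol ethers with electrophilic trapping of the alkenylcopper, which has been run on 2-substituted 5-lithio-2,3-dihydrofurans with primary alkyl ligands. No ring is closed (the dihydrofuran opens) and no stereocentre is created; C1 keeps its (S) configuration because none of its four bonds takes part. The step needs E geometry at C3=C4: inversion at C4 during the shift leaves copper where oxygen was, cis to C2, and methylation with retention puts CH3 there and C5 trans to C2, an outcome enforced by the ring, which holds O cis to C2 in the precursor. It also needs site-selective metallation, secured by the stannyl group (exchange is far faster than deprotonation of a furan C–H or of C1–H), and an inert chain, secured by the TBS ether, which offers no electrophilic carbon and lies too far from C5 for elimination.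

Step 14
Reactants: 30 (1S)-carbinol with C14 OTBS
Product: 31 (1S,3E,7E,11E)-14-[(tert-butyldimethylsilyl)oxy]-1-(furan-3-yl)-4,8,12,16-trimethylheptadeca-3,7,11-trien-1-yl acetate (C14 epimers)
Conditions: Ac2O, pyridine, DMAP (cat.), CH2Cl2, 0 °C → rt
Reagents that add atoms: acetic anhydride, CC(=O)OC(C)=O
Why: DMAP-catalysed acylation takes place at oxygen, so the C1–O bond and the (S) configuration are retained.

Step 15
Reactants: 31 C1 acetate with C14 OTBS
Product: 32 (1S,3E,7E,11E)-1-(furan-3-yl)-14-hydroxy-4,8,12,16-trimethylheptadeca-3,7,11-trien-1-yl acetate (C14 epimers)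
Conditions: HF·pyridine, excess pyridine, THF, 0 °C → rt
Reagents that add atoms: none
Why: Fluoride-driven desilylation in a pyridine-buffered medium that is neither basic enough to cleave the acetate nor acidic enough to ionise the furylcarbinyl ester or attack the furan.

Step 16
Reactants: 32 C1 acetate with C14 OH
Product: 33 (1S,3E,7E,11E)-1-(furan-3-yl)-4,8,12,16-trimethyl-14-oxoheptadeca-3,7,11-trien-1-yl acetate (target)
Conditions: Dess–Martin periodinane, pyridine, CH2Cl2, 0 °C → rt
Reagents that add atoms: none
Why: Dess–Martin oxidation works under near-neutral conditions known to turn homoallylic alcohols into β,γ-unsaturated ketones without moving the alkene, it merges both C14 epimers into one compound, and furan, acetate and C1 are unaffected.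

Compound list
1 | 3-furaldehyde | O=Cc1ccoc1 | starting material
2 | methyl acrylate | C=CC(=O)OC | starting material
3 | methyl 4-(furan-3-yl)-4-oxobutanoate | COC(=O)CCC(=O)c1ccoc1 | intermediate
4 | methyl (4S)-4-(furan-3-yl)-4-hydroxybutanoate | O[C@@H](CCC(=O)OC)c1ccoc1 | intermediate
5 | (5S)-5-(furan-3-yl)oxolan-2-one | O1[C@@H](CCC1=O)c1ccoc1 | intermediate
6 | (5S)-5-(furan-3-yl)oxolan-2-ol, both anomers | O1[C@@H](CCC1O)c1ccoc1 | intermediate
7 | (2S)-2-(furan-3-yl)-5-(phenylsulfonyl)oxolane, both C5 epimers | O1[C@@H](CCC1S(=O)(=O)c1ccccc1)c1ccoc1 | intermediate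
8 | (2S)-2-(furan-3-yl)-5-(phenylsulfonyl)-5-(tributylstannyl)oxolane | O1[C@@H](CCC1([Sn](CCCC)(CCCC)CCCC)S(=O)(=O)c1ccccc1)c1ccoc1 | intermediate
9 | tributyl[(5S)-5-(furan-3-yl)-4,5-dihydrofuran-2-yl]stannane | O1[C@@H](CC=C1[Sn](CCCC)(CCCC)CCCC)c1ccoc1 | intermediate
10 | isovaleraldehyde | CC(C)CC=O | starting material
11 | propargyl bromide | C#CCBr | starting material
12 | (±)-6-methylhept-1-yn-4-ol | C#CCC(O)CC(C)C | intermediate
13 | (±)-tert-butyldimethyl[(6-methylhept-1-yn-4-yl)oxy]silane | C#CCC(O[Si](C)(C)C(C)(C)C)CC(C)C | intermediate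
14 | ethylene oxide | C1CO1 | starting material
15 | {(1E)-4-[(tert-butyldimethylsilyl)oxy]-2,6-dimethylhept-1-en-1-yl}dimethylalane | C[Al](C)/C=C(\C)CC(O[Si](C)(C)C(C)(C)C)CC(C)C | intermediate
16 | lithium butyl{(1E)-4-[(tert-butyldimethylsilyl)oxy]-2,6-dimethylhept-1-en-1-yl}dimethylaluminate | [Li+].CCCC[Al-](C)(C)/C=C(\C)CC(O[Si](C)(C)C(C)(C)C)CC(C)C | intermediate
17 | (±)-(3E)-6-[(tert-butyldimethylsilyl)oxy]-4,8-dimethylnon-3-en-1-ol | OCC/C=C(\C)CC(O[Si](C)(C)C(C)(C)C)CC(C)C | intermediate
18 | (±)-tert-butyl{[(6E)-9-iodo-2,6-dimethylnon-6-en-4-yl]oxy}dimethylsilane | ICC/C=C(\C)CC(O[Si](C)(C)C(C)(C)C)CC(C)C | intermediate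
19 | 2,3-dihydrofuran | C1CC=CO1 | starting material
20 | 5-lithio-2,3-dihydrofuran | [Li]C1=CCCO1 | intermediate
21 | (±)-5-{(3E)-6-[(tert-butyldimethylsilyl)oxy]-4,8-dimethylnon-3-en-1-yl}-2,3-dihydrofuran | O1CCC=C1CC/C=C(\C)CC(O[Si](C)(C)C(C)(C)C)CC(C)C | intermediate
22 | (±)-(3E,7E)-10-[(tert-butyldimethylsilyl)oxy]-4,8,12-trimethyltrideca-3,7-dien-1-ol | OCC/C=C(\C)CC/C=C(\C)CC(O[Si](C)(C)C(C)(C)C)CC(C)C | intermediate
23 | (±)-tert-butyl{[(6E,10E)-13-iodo-2,6,10-trimethyltrideca-6,10-dien-4-yl]oxy}dimethylsilane | ICC/C=C(\C)CC/C=C(\C)CC(O[Si](C)(C)C(C)(C)C)CC(C)C | intermediate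
24 | methyl iodide | CI | starting material
25 | {(3E,7E)-10-[(tert-butyldimethylsilyl)oxy]-4,8,12-trimethyltrideca-3,7-dien-1-yl}lithium | [Li]CC/C=C(\C)CC/C=C(\C)CC(O[Si](C)(C)C(C)(C)C)CC(C)C | intermediate
26 | {(3E,7E)-10-[(tert-butyldimethylsilyl)oxy]-4,8,12-trimethyltrideca-3,7-dien-1-yl}copper(I) | [Cu]CC/C=C(\C)CC/C=C(\C)CC(O[Si](C)(C)C(C)(C)C)CC(C)C | intermediate
27 | [(5S)-5-(furan-3-yl)-4,5-dihydrofuran-2-yl]lithium | O1[C@@H](CC=C1[Li])c1ccoc1 | intermediate
28 | lithium [(5S)-5-(furan-3-yl)-4,5-dihydrofuran-2-yl](C5–C16 alkyl)cuprate | [Li+].O1[C@@H](CC=C1[Cu-]CC/C=C(\C)CC/C=C(\C)CC(O[Si](C)(C)C(C)(C)C)CC(C)C)c1ccoc1 | intermediate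
29 | lithium (1S)-alkoxide of the ring-opened C4 alkenylcopper, Cu cis to C2 | [Li+].[O-][C@@H](C/C=C(\[Cu])CC/C=C(\C)CC/C=C(\C)CC(O[Si](C)(C)C(C)(C)C)CC(C)C)c1ccoc1 | intermediate
30 | (1S,3E,7E,11E)-14-[(tert-butyldimethylsilyl)oxy]-1-(furan-3-yl)-4,8,12,16-trimethylheptadeca-3,7,11-trien-1-ol, C14 epimers | O[C@@H](C/C=C(\C)CC/C=C(\C)CC/C=C(\C)CC(O[Si](C)(C)C(C)(C)C)CC(C)C)c1ccoc1 | intermediate
31 | (1S,3E,7E,11E)-14-[(tert-butyldimethylsilyl)oxy]-1-(furan-3-yl)-4,8,12,16-trimethylheptadeca-3,7,11-trien-1-yl acetate, C14 epimers | CC(=O)O[C@@H](C/C=C(\C)CC/C=C(\C)CC/C=C(\C)CC(O[Si](C)(C)C(C)(C)C)CC(C)C)c1ccoc1 | intermediate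
32 | (1S,3E,7E,11E)-1-(furan-3-yl)-14-hydroxy-4,8,12,16-trimethylheptadeca-3,7,11-trien-1-yl acetate, C14 epimers | CC(=O)O[C@@H](C/C=C(\C)CC/C=C(\C)CC/C=C(\C)CC(O)CC(C)C)c1ccoc1 | intermediate
33 | (1S,3E,7E,11E)-1-(furan-3-yl)-4,8,12,16-trimethyl-14-oxoheptadeca-3,7,11-trien-1-yl acetate | CC(=O)O[C@@H](C/C=C(\C)CC/C=C(\C)CC/C=C(\C)CC(=O)CC(C)C)c1ccoc1 | target

Total step count: 16. Longest linear sequence: 11 (steps 6–16, from isovaleraldehyde). The stannane branch (steps 1–5) joins at step 13.

Steps most likely to fail

1. Step 13. The primary alkylcopper may decay before the cuprate forms. Ligand migration in the 1:1:1 cuprate may be slow or incomplete. The alkenylcopper may also be protonated before it is methylated. The fallback sets out from 9 and 23 and splits the two bond formations into separate reactions that need no copper. Alkenyllithium 27, made from 9 as before, is alkylated directly by iodide 23 (THF, −78 °C → rt) to give the 5-alkyl-2-(3-furyl)-2,3-dihydrofuran F1. Nickel-catalysed coupling with MeMgBr under the conditions of step 11 then replaces the ring oxygen by methyl with retention, which also gives E C3=C4. The fallback returns to the route at 30.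

2. Step 5. The α-sulfonyl carbanion of the five-membered ring may break down before it is stannylated. The acid-labile stannyl enol ether may also lose tin by protonation during elimination or purification. The fallback sets out from lactone 5 and avoids the lactol and sulfone altogether. Enolisation with KHMDS and O-phosphorylation with (PhO)2P(O)Cl (THF, −78 °C) give the ketene acetal phosphate F2. Palladium-catalysed stannylation (Pd(PPh3)4, Me3SnSnMe3, LiCl, THF, reflux) gives the trimethylstannane F3. Exchange with MeLi at −78 °C returns to the route at 27 inside step 13.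

3. Step 8. Transfer of the alkenyl ligand from the aluminate to the epoxide may be inefficient, with methyl or butyl transfer competing. The fallback sets out from alane 15 (made from 13 as in step 8) and builds C9–C10 by cross-coupling and hydroboration instead of epoxide opening. Palladium-catalysed alkenyl–alkenyl coupling of 15 with vinyl bromide (Pd(PPh3)4, THF) gives the (E)-diene F4. 9-BBN adds only to the monosubstituted terminal alkene to give the B-alkyl borane F5. Oxidation with NaOH/H2O2 returns to the route at 17.

Further compounds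
F1 | step 13 | (2S)-5-{(3E,7E)-10-[(tert-butyldimethylsilyl)oxy]-4,8,12-trimethyltrideca-3,7-dien-1-yl}-2-(furan-3-yl)-2,3-dihydrofuran | O1[C@@H](CC=C1CC/C=C(\C)CC/C=C(\C)CC(O[Si](C)(C)C(C)(C)C)CC(C)C)c1ccoc1
F2 | step 5 | (5S)-5-(furan-3-yl)-4,5-dihydrofuran-2-yl diphenyl phosphate | O1[C@@H](CC=C1OP(=O)(Oc1ccccc1)Oc1ccccc1)c1ccoc1
F3 | step 5 | [(5S)-5-(furan-3-yl)-4,5-dihydrofuran-2-yl]trimethylstannane | O1[C@@H](CC=C1[Sn](C)(C)C)c1ccoc1
F4 | step 8 | (±)-tert-butyl{[(6E)-2,6-dimethylnona-6,8-dien-4-yl]oxy}dimethylsilane | C=C/C=C(\C)CC(O[Si](C)(C)C(C)(C)C)CC(C)C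
F5 | step 8 | (±)-9-{(3E)-6-[(tert-butyldimethylsilyl)oxy]-4,8-dimethylnon-3-en-1-yl}-9-borabicyclo[3.3.1]nonane | CC(C)CC(O[Si](C)(C)C(C)(C)C)C/C(C)=C/CCB1C2CCCC1CCC2
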